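**Retrosynthetic overview**

1. Acredinone A ⇐ removal of two MOM ethers ⇐ intramolecular aldol condensation of a 1,2-diarylethanone Ar–CO–CH2–Ar, in which both aryl groups are the same protected benzophenone unit.
2. Ar–CO–CH2–Ar ⇐ decarboxylation of an allyl β-keto ester ⇐ oxidation of the β-hydroxy ester from the key intermolecular aldol addition of the lithium enolate of Ar–CH2–CO2allyl to Ar–CHO.
3. Both aldol partners ⇐ one ortho-allyl benzophenone Ar–CH2CH=CH2 (isomerization/cleavage gives the aldehyde; cleavage/oxidation/esterification gives the ester).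
4. Allyl benzophenone ⇐ 2,6-dimethoxyphenyllithium + a pentasubstituted benzaldehyde, then oxidation; that aldehyde ⇐ 2,5-dimethoxytoluene by formylation, directed ortho-lithiation/allylation, selective O-demethylation and MOM protection.
5. Ring order: the three benzene rings are bought; the cyclopentenone ring of the indenone is the only ring formed, and it is formed last (step 15).

Assumption: the target SMILES has no stereocentre and no stereodescriptor, so acredinone A is made as the one achiral constitution drawn; stereocentres in intermediates are racemic or mixed and are all erased.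

Abbreviation used in names: Ar = 2-(2,6-dimethoxybenzoyl)-6-methoxy-3-(methoxymethoxy)-5-methylphenyl.

**Route**

Step 1
Reactants: 1 2,5-dimethoxytoluene
Product: 2 2,5-dimethoxy-4-methylbenzaldehyde
Conditions: Cl2CHOMe (1.2 equiv), TiCl4 (2 equiv), CH2Cl2, 0 °C; then ice/H2O
Reagents that add atoms: dichloromethyl methyl ether COC(Cl)Cl (formyl carbon); water O (carbonyl oxygen, on hydrolytic work-up)
Why: Rieche formylation (electrophilic aromatic substitution) goes to the position para to the methyl group and ortho to a methoxy group, and hydrolysis of the α-chloro ether on work-up releases the aldehyde.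

Step 2
Reactants: 2 2,5-dimethoxy-4-methylbenzaldehyde
Product: 5 3,6-dimethoxy-4-methyl-2-(prop-2-en-1-yl)benzaldehyde, via lithium α-amino alkoxide 3 (not isolated), via ortho-lithiated α-amino alkoxide 4 (not isolated)
Conditions: Me2NCH2CH2N(Me)Li (from Me2NCH2CH2NHMe + n-BuLi), THF, −20 °C; n-BuLi (3 equiv), −20 °C, 12 h; CuBr·SMe2 (10 mol %), allyl bromide (excess), −78 °C → rt; then H2O
Reagents that add atoms: allyl bromide C=CCBr
Why: Comins directed ortho-metalation: the in situ α-amino alkoxide masks the aldehyde and, together with the neighbouring methoxy group, directs n-BuLi to the only free ortho carbon, and the aryllithium is allylated under CuBr·SMe2 catalysis before aqueous work-up returns the aldehyde.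

Step 3
Reactants: 5 3,6-dimethoxy-4-methyl-2-(prop-2-en-1-yl)benzaldehyde
Product: 6 6-hydroxy-3-methoxy-4-methyl-2-(prop-2-en-1-yl)benzaldehyde
Conditions: BCl3 (1.2 equiv), CH2Cl2, −78 → 0 °C; then H2O
Reagents that add atoms: none
Why: Chelation-controlled Lewis-acid ether cleavage: BCl3 bridges the formyl oxygen and the ortho methoxy oxygen, so only that methyl ether is cut and the methoxy group between allyl and methyl stays.

Step 4
Reactants: 6 6-hydroxy-3-methoxy-4-methyl-2-(prop-2-en-1-yl)benzaldehyde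
Product: 7 3-methoxy-6-(methoxymethoxy)-4-methyl-2-(prop-2-en-1-yl)benzaldehyde
Conditions: MOMCl (1.5 equiv), iPr2NEt (2 equiv), CH2Cl2, 0 °C → rt
Reagents that add atoms: chloromethyl methyl ether COCCl
Why: O-alkylation of the phenol (Williamson-type) gives a MOM acetal that survives organolithiums, oxidants and bases and is removed by acid at the very end.

Step 5
Reactants: 7 3-methoxy-6-(methoxymethoxy)-4-methyl-2-(prop-2-en-1-yl)benzaldehyde; 8 1,3-dimethoxybenzene
Product: 10 (2,6-dimethoxyphenyl)[3-methoxy-6-(methoxymethoxy)-4-methyl-2-(prop-2-en-1-yl)phenyl]methanol (racemic), via 2,6-dimethoxyphenyllithium 9 (not isolated)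
Conditions: 8, n-BuLi, THF, 0 °C → rt, 2 h; then 7, −78 → 0 °C; then H2O
Reagents that add atoms: none
Why: Directed ortho-lithiation of 1,3-dimethoxybenzene between its two methoxy groups and 1,2-addition of the aryllithium to the aldehyde give the carbinol, whose racemic stereocentre is erased in step 6.

Step 6
Reactants: 10 (2,6-dimethoxyphenyl)[3-methoxy-6-(methoxymethoxy)-4-methyl-2-(prop-2-en-1-yl)phenyl]methanol
Product: 11 (2,6-dimethoxyphenyl)[3-methoxy-6-(methoxymethoxy)-4-methyl-2-(prop-2-en-1-yl)phenyl]methanone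
Conditions: Dess–Martin periodinane (1.5 equiv), CH2Cl2, rt
Reagents that add atoms: none
Why: Dess–Martin oxidation turns the hindered diarylcarbinol into the tetra-ortho-substituted benzophenone under neutral conditions that leave the allyl group and the MOM ether alone.

Step 7
Reactants: 11 (2,6-dimethoxyphenyl)[3-methoxy-6-(methoxymethoxy)-4-methyl-2-(prop-2-en-1-yl)phenyl]methanone
Product: 12 (2,6-dimethoxyphenyl){3-methoxy-6-(methoxymethoxy)-4-methyl-2-[(1E)-prop-1-en-1-yl]phenyl}methanone
Conditions: RuHCl(CO)(PPh3)3 (5 mol %), toluene, 90 °C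
Reagents that add atoms: none
Why: Ruthenium-hydride-catalysed alkene isomerization (hydrometalation/β-hydride elimination) moves the terminal double bond to the more stable internal position; the E isomer predominates and the E/Z ratio is irrelevant for step 8.

Step 8
Reactants: 12 (2,6-dimethoxyphenyl){3-methoxy-6-(methoxymethoxy)-4-methyl-2-[(1E)-prop-1-en-1-yl]phenyl}methanone
Product: 14 2-(2,6-dimethoxybenzoyl)-6-methoxy-3-(methoxymethoxy)-5-methylbenzaldehyde, via syn-diol 13 (not isolated)
Conditions: OsO4 (2 mol %), NaIO4 (4 equiv), 2,6-lutidine, dioxane/H2O, rt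
Reagents that add atoms: osmium tetroxide O=[Os](=O)(=O)=O (delivers the oxygen); sodium periodate [Na+].[O-]I(=O)(=O)=O (terminal oxidant that restores it)
Why: Lemieux–Johnson oxidation: OsO4 syn-dihydroxylates the propenyl group and NaIO4 cleaves the diol to the aryl aldehyde without touching the electron-rich rings.

Step 9
Reactants: 11 (2,6-dimethoxyphenyl)[3-methoxy-6-(methoxymethoxy)-4-methyl-2-(prop-2-en-1-yl)phenyl]methanone
Product: 16 [2-(2,6-dimethoxybenzoyl)-6-methoxy-3-(methoxymethoxy)-5-methylphenyl]acetaldehyde, via diol 15 (not isolated)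
Conditions: OsO4 (2 mol %), NaIO4 (4 equiv), 2,6-lutidine, dioxane/H2O, rt; used crude
Reagents that add atoms: osmium tetroxide O=[Os](=O)(=O)=O (delivers the oxygen); sodium periodate [Na+].[O-]I(=O)(=O)=O (terminal oxidant that restores it)
Why: Lemieux–Johnson oxidation of the terminal alkene removes one carbon and leaves the arylacetaldehyde, which is oxidized at once to avoid self-condensation.

Step 10
Reactants: 16 [2-(2,6-dimethoxybenzoyl)-6-methoxy-3-(methoxymethoxy)-5-methylphenyl]acetaldehyde
Product: 17 [2-(2,6-dimethoxybenzoyl)-6-methoxy-3-(methoxymethoxy)-5-methylphenyl]acetic acid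
Conditions: NaClO2, NaH2PO4, 2-methyl-2-butene (excess), t-BuOH/H2O, 0 °C → rt
Reagents that add atoms: sodium chlorite [Na+].[O-]Cl=O
Why: Pinnick oxidation converts the aldehyde to the acid at buffered pH, and 2-methyl-2-butene traps HOCl so the electron-rich rings are not chlorinated.

Step 11
Reactants: 17 [2-(2,6-dimethoxybenzoyl)-6-methoxy-3-(methoxymethoxy)-5-methylphenyl]acetic acid
Product: 18 prop-2-en-1-yl [2-(2,6-dimethoxybenzoyl)-6-methoxy-3-(methoxymethoxy)-5-methylphenyl]acetate
Conditions: allyl bromide, K2CO3, DMF, rt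
Reagents that add atoms: allyl bromide C=CCBr
Why: SN2 O-alkylation of the carboxylate gives the normal allyl ester, chosen because it is later removed by a palladium catalyst under neutral conditions.

Step 12 (key C–C bond formation)
Reactants: 18 prop-2-en-1-yl [2-(2,6-dimethoxybenzoyl)-6-methoxy-3-(methoxymethoxy)-5-methylphenyl]acetate; 14 2-(2,6-dimethoxybenzoyl)-6-methoxy-3-(methoxymethoxy)-5-methylbenzaldehyde
Product: 20 prop-2-en-1-yl 3-hydroxy-2,3-bis(Ar)propanoate (diastereomer mixture), via lithium ester enolate 19 (not isolated)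
Conditions: 18, LiN(SiMe3)2 (1.1 equiv), THF, −78 °C, 30 min; then 14, −78 °C, 2 h; AcOH quench at −78 °C
Reagents that add atoms: none
Why: Intermolecular aldol addition: the preformed lithium ester enolate adds to the aldehyde (the tetra-ortho-substituted ketones are inert), the cold acidic quench prevents retro-aldol, and the two new stereocentres, formed as a mixture, are both erased in steps 13 to 15.

Step 13
Reactants: 20 prop-2-en-1-yl 3-hydroxy-2,3-bis(Ar)propanoate
Product: 21 prop-2-en-1-yl 3-oxo-2,3-bis(Ar)propanoate (racemic, keto/enol)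
Conditions: Dess–Martin periodinane (2 equiv), CH2Cl2, rt
Reagents that add atoms: none
Why: Dess–Martin oxidation of the benzylic alcohol, which stays available through the open hydroxy ketone even if part of 20 rests as its five-membered lactol, gives the β-keto ester without base and so without retro-aldol cleavage.

Step 14
Reactants: 21 prop-2-en-1-yl 3-oxo-2,3-bis(Ar)propanoate
Product: 23 1,2-bis(Ar)ethan-1-one, via β-keto acid 22 (not isolated)
Conditions: Pd(PPh3)4 (5 mol %), morpholine (3 equiv), THF, rt → 40 °C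
Reagents that add atoms: none
Why: Tsuji–Trost deallylation: Pd(PPh3)4 ionizes the allyl ester, morpholine captures the π-allyl unit, and the freed β-keto acid decarboxylates to the ketone under neutral conditions.

Step 15
Reactants: 23 1,2-bis(Ar)ethan-1-one
Product: 25 2-(Ar)-3-(2,6-dimethoxyphenyl)-7-methoxy-4-(methoxymethoxy)-6-methyl-1H-inden-1-one, via 3-hydroxyindanone 24 (not isolated)
Conditions: NaOMe (0.5 equiv), MeOH/THF, 50 °C
Reagents that add atoms: none
Why: Intramolecular aldol condensation: the benzylic ketone enolate attacks the ortho benzophenone carbonyl in a five-membered ring closure (attack on the other benzophenone would need a four-membered ring), and E1cB loss of water gives the conjugated indenone.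

Step 16
Reactants: 25 2-(Ar)-3-(2,6-dimethoxyphenyl)-7-methoxy-4-(methoxymethoxy)-6-methyl-1H-inden-1-one
Product: 26 acredinone A
Conditions: conc. HCl (cat.), MeOH, 50 °C
Reagents that add atoms: none
Why: Acid-catalysed acetal exchange with methanol cleaves both MOM ethers (and would dehydrate any residual 24), while the aryl methyl ethers and the indenone are stable.

**Compound list**

1 | 2,5-dimethoxytoluene | Cc1cc(OC)ccc1OC | starting material
2 | 2,5-dimethoxy-4-methylbenzaldehyde | O=Cc1cc(OC)c(C)cc1OC | intermediate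
3 | lithium (2,5-dimethoxy-4-methylphenyl){[2-(dimethylamino)ethyl](methyl)amino}methanolate (racemic, not isolated) | [Li]OC(N(C)CCN(C)C)c1cc(OC)c(C)cc1OC | intermediate
4 | 6-lithio derivative of 3, lithium on the ring carbon between the aminal carbon and the 5-methoxy group (racemic, not isolated) | [Li]OC(N(C)CCN(C)C)c1c([Li])c(OC)c(C)cc1OC | intermediate
5 | 3,6-dimethoxy-4-methyl-2-(prop-2-en-1-yl)benzaldehyde | O=Cc1c(CC=C)c(OC)c(C)cc1OC | intermediate
6 | 6-hydroxy-3-methoxy-4-methyl-2-(prop-2-en-1-yl)benzaldehyde | O=Cc1c(CC=C)c(OC)c(C)cc1O | intermediate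
7 | 3-methoxy-6-(methoxymethoxy)-4-methyl-2-(prop-2-en-1-yl)benzaldehyde | O=Cc1c(CC=C)c(OC)c(C)cc1OCOC | intermediate
8 | 1,3-dimethoxybenzene | COc1cccc(OC)c1 | starting material
9 | 2,6-dimethoxyphenyllithium (not isolated) | [Li]c1c(OC)cccc1OC | intermediate
10 | (2,6-dimethoxyphenyl)[3-methoxy-6-(methoxymethoxy)-4-methyl-2-(prop-2-en-1-yl)phenyl]methanol (racemic) | OC(c1c(OC)cccc1OC)c1c(CC=C)c(OC)c(C)cc1OCOC | intermediate
11 | (2,6-dimethoxyphenyl)[3-methoxy-6-(methoxymethoxy)-4-methyl-2-(prop-2-en-1-yl)phenyl]methanone | O=C(c1c(OC)cccc1OC)c1c(CC=C)c(OC)c(C)cc1OCOC | intermediate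
12 | (2,6-dimethoxyphenyl){3-methoxy-6-(methoxymethoxy)-4-methyl-2-[(1E)-prop-1-en-1-yl]phenyl}methanone | O=C(c1c(OC)cccc1OC)c1c(/C=C/C)c(OC)c(C)cc1OCOC | intermediate
13 | rac-(1R,2R)-1-(Ar)propane-1,2-diol, the syn-diol of 12, one enantiomer drawn (not isolated) | C[C@H]([C@@H](c1c(C(=O)c2c(OC)cccc2OC)c(OCOC)cc(C)c1OC)O)O | intermediate
14 | 2-(2,6-dimethoxybenzoyl)-6-methoxy-3-(methoxymethoxy)-5-methylbenzaldehyde | O=Cc1c(C(=O)c2c(OC)cccc2OC)c(OCOC)cc(C)c1OC | intermediate
15 | 3-(Ar)propane-1,2-diol (racemic, not isolated) | OCC(O)Cc1c(C(=O)c2c(OC)cccc2OC)c(OCOC)cc(C)c1OC | intermediate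
16 | [2-(2,6-dimethoxybenzoyl)-6-methoxy-3-(methoxymethoxy)-5-methylphenyl]acetaldehyde | O=CCc1c(C(=O)c2c(OC)cccc2OC)c(OCOC)cc(C)c1OC | intermediate
17 | [2-(2,6-dimethoxybenzoyl)-6-methoxy-3-(methoxymethoxy)-5-methylphenyl]acetic acid | OC(=O)Cc1c(C(=O)c2c(OC)cccc2OC)c(OCOC)cc(C)c1OC | intermediate
18 | prop-2-en-1-yl [2-(2,6-dimethoxybenzoyl)-6-methoxy-3-(methoxymethoxy)-5-methylphenyl]acetate | C=CCOC(=O)Cc1c(C(=O)c2c(OC)cccc2OC)c(OCOC)cc(C)c1OC | intermediate
19 | lithium enolate of 18 (enolate geometry not defined, not isolated) | C=CCOC(O[Li])=Cc1c(C(=O)c2c(OC)cccc2OC)c(OCOC)cc(C)c1OC | intermediate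
20 | prop-2-en-1-yl 3-hydroxy-2,3-bis(Ar)propanoate (racemic diastereomer mixture) | C=CCOC(=O)C(c1c(C(=O)c2c(OC)cccc2OC)c(OCOC)cc(C)c1OC)C(O)c1c(C(=O)c2c(OC)cccc2OC)c(OCOC)cc(C)c1OC | intermediate
21 | prop-2-en-1-yl 3-oxo-2,3-bis(Ar)propanoate (racemic) | C=CCOC(=O)C(c1c(C(=O)c2c(OC)cccc2OC)c(OCOC)cc(C)c1OC)C(=O)c1c(C(=O)c2c(OC)cccc2OC)c(OCOC)cc(C)c1OC | intermediate
22 | 3-oxo-2,3-bis(Ar)propanoic acid (racemic, not isolated) | OC(=O)C(c1c(C(=O)c2c(OC)cccc2OC)c(OCOC)cc(C)c1OC)C(=O)c1c(C(=O)c2c(OC)cccc2OC)c(OCOC)cc(C)c1OC | intermediate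
23 | 1,2-bis(Ar)ethan-1-one | O=C(Cc1c(C(=O)c2c(OC)cccc2OC)c(OCOC)cc(C)c1OC)c1c(C(=O)c2c(OC)cccc2OC)c(OCOC)cc(C)c1OC | intermediate
24 | 2-(Ar)-3-(2,6-dimethoxyphenyl)-3-hydroxy-7-methoxy-4-(methoxymethoxy)-6-methyl-2,3-dihydro-1H-inden-1-one (racemic diastereomer mixture, not isolated) | O=C1C(c2c(C(=O)c3c(OC)cccc3OC)c(OCOC)cc(C)c2OC)C(O)(c2c(OC)cccc2OC)c2c(OCOC)cc(C)c(OC)c21 | intermediate
25 | 2-(Ar)-3-(2,6-dimethoxyphenyl)-7-methoxy-4-(methoxymethoxy)-6-methyl-1H-inden-1-one (bis-MOM acredinone A) | COc1cccc(OC)c1C(=O)c1c(OCOC)cc(C)c(OC)c1C1=C(c2c(OC)cccc2OC)c2c(OCOC)cc(C)c(OC)c2C1=O | intermediate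
26 | acredinone A, 2-[2-(2,6-dimethoxybenzoyl)-3-hydroxy-6-methoxy-5-methylphenyl]-3-(2,6-dimethoxyphenyl)-4-hydroxy-7-methoxy-6-methyl-1H-inden-1-one (achiral) | COc1cccc(OC)c1C(=O)c1c(O)cc(C)c(OC)c1C1=C(c2c(OC)cccc2OC)c2c(O)cc(C)c(OC)c2C1=O | target

**Step count and weak points**

Total steps: 16. Longest linear sequence: 14 steps (1 to 6, 9 to 11, 12 to 16); steps 7 and 8 form the side branch to aldehyde 14.

Step 2 (directed ortho-lithiation/allylation) may give poor regiocontrol or a low allylation yield. The fallback sets out from 2 and comes back at 7, so steps 3 and 4 are no longer needed. BBr3 in CH2Cl2 removes both methyl ethers to give 2,5-dihydroxy-4-methylbenzaldehyde F1. The non-chelated 5-hydroxyl is allylated selectively (allyl bromide, NaHCO3, KI, MeCN) to give 2-hydroxy-4-methyl-5-(prop-2-en-1-yloxy)benzaldehyde F2, and MOMCl/iPr2NEt then gives 2-(methoxymethoxy)-4-methyl-5-(prop-2-en-1-yloxy)benzaldehyde F3. An aromatic Claisen rearrangement (N,N-diethylaniline, 190 °C) can deliver the allyl group only to the one free ortho carbon, giving 3-hydroxy-6-(methoxymethoxy)-4-methyl-2-(prop-2-en-1-yl)benzaldehyde F4. MeI/K2CO3 in acetone methylates the new phenol to 7.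

Step 12 (aldol between two di-ortho-substituted partners) may stall or revert. The fallback sets out from 17 (with 14) and comes back at 23, so the ester and the palladium step drop out. Acid 17 is doubly deprotonated with LiN(iPr)2 (2.2 equiv, THF, 0 °C) to dilithium 2-(Ar)ethene-1,1-diolate F5, a more nucleophilic carboxylic acid dianion whose addition to 14 at −78 °C is less reversible. This gives 3-hydroxy-2,3-bis(Ar)propanoic acid F6. Dess–Martin oxidation of F6 gives β-keto acid 22, which loses CO2 on gentle warming to give 23.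

Step 15 (enolate attack on a tetra-ortho-substituted ketone) may not close, or may stop at 24. The fallback sets out from 23 and comes back at 25. TMSOTf/Et3N in CH2Cl2 converts 23 into the silyl enol ether [1,2-bis(Ar)ethenyl]oxy(trimethyl)silane F7. BF3·OEt2 (CH2Cl2, −78 → 0 °C) then activates the benzophenone carbonyl for an intramolecular Mukaiyama aldol to 24, whose tertiary doubly benzylic hydroxyl ionizes under the same Lewis acid and loses water to give 25. Any MOM loss at this stage is harmless because step 16 follows.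

**Further compounds**

F1 | step 2 | 2,5-dihydroxy-4-methylbenzaldehyde | O=Cc1cc(O)c(C)cc1O
F2 | step 2 | 2-hydroxy-4-methyl-5-(prop-2-en-1-yloxy)benzaldehyde | O=Cc1cc(OCC=C)c(C)cc1O
F3 | step 2 | 2-(methoxymethoxy)-4-methyl-5-(prop-2-en-1-yloxy)benzaldehyde | O=Cc1cc(OCC=C)c(C)cc1OCOC
F4 | step 2 | 3-hydroxy-6-(methoxymethoxy)-4-methyl-2-(prop-2-en-1-yl)benzaldehyde | O=Cc1c(CC=C)c(O)c(C)cc1OCOC
F5 | step 12 | dilithium 2-(Ar)ethene-1,1-diolate | [Li]OC(O[Li])=Cc1c(C(=O)c2c(OC)cccc2OC)c(OCOC)cc(C)c1OC
F6 | step 12 | 3-hydroxy-2,3-bis(Ar)propanoic acid (racemic diastereomer mixture) | OC(=O)C(c1c(C(=O)c2c(OC)cccc2OC)c(OCOC)cc(C)c1OC)C(O)c1c(C(=O)c2c(OC)cccc2OC)c(OCOC)cc(C)c1OC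
F7 | step 15 | [1,2-bis(Ar)ethenyl]oxy(trimethyl)silane (enol ether geometry not defined) | C[Si](C)(C)OC(=Cc1c(C(=O)c2c(OC)cccc2OC)c(OCOC)cc(C)c1OC)c1c(C(=O)c2c(OC)cccc2OC)c(OCOC)cc(C)c1OC
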